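**Assumptions:** Orsellinic acid, atraric acid (methyl 2,4-dihydroxy-3,6-dimethylbenzoate) and mono-tert-butyl fumarate are commercial. The C8a centre equilibrates through the 8-enol, so the reduction funnels to the isomer with C1 and the new C8–O trans. The sparteine antipode that gives 7R is found empirically. The target is (7R,8S,8aS).

## Retrosynthetic overview
- The target (**1**) comes from esterifying the C8 secondary OH of alcohol **2** with bis-TBS-orsellinic acid **3** (from orsellinic acid **4**), then removing the TBS and tert-butyl groups.
- **2** comes from C8-selective reduction of the 8-oxo (enol) dienone **5**, which sets C8 and C8a.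
- **5** comes from acid-catalysed cyclodehydration (pyran ring closure) of the dearomatised quinol **6**. **6** comes from enantioselective hydroxylative dearomatisation of phenol **7**, which forms ring A and the C7 centre.
- **7** comes from reductive opening of isocoumarin **8**. **8** comes from lateral acylation of atraric acid **9** with Weinreb amide **10**, which is made from mono-tert-butyl fumarate **11**.

## Forward route

**Step 1**
Reactants: **11** mono-tert-butyl fumarate; **12** N,O-dimethylhydroxylamine hydrochloride
Product: **10** tert-butyl (E)-4-[methoxy(methyl)amino]-4-oxobut-2-enoate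
Conditions: EDC·HCl, HOBt, DIPEA, CH2Cl2, 0 °C → rt
Reagents that add atoms: N,O-dimethylhydroxylamine hydrochloride, CNOC.Cl
Why: Carbodiimide Weinreb amidation gives an acyl donor that stops at the ketone, and the E-alkene and tert-butyl ester are untouched.

**Step 2**
Reactants: **4** orsellinic acid; **13** TBSCl
Product: **3** 2,4-bis(TBSO)-6-methylbenzoic acid
Conditions: TBSCl (4 equiv), imidazole, DMF, rt; then K2CO3, MeOH/THF/H2O, rt
Reagents that add atoms: TBSCl, CC(C)(C)[Si](C)(C)Cl
Why: Per-silylation followed by selective hydrolysis of the labile silyl ester leaves the acid with both phenols as TBS ethers.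

**Step 3**
Reactants: **9** atraric acid; **10** Weinreb amide
Product: **8** tert-butyl (E)-3-(6,8-dihydroxy-7-methyl-1-oxo-1H-isochromen-3-yl)acrylate
Conditions: LDA (5 equiv), THF, –78 → 0 °C, add **10**; then aq. NH4Cl
Reagents that add atoms: none
Why: Lateral (ortho-toluate) metalation of the 6-CH3 is followed by Weinreb acylation. The resulting ketone (as its enolate) closes onto the ortho methyl ester with loss of MeOH (enol lactonisation) to give the isocoumarin. No stereocentre is formed.

**Step 4**
Reactants: **8**
Product: **7** tert-butyl (E)-5-[3,5-dihydroxy-2-(hydroxymethyl)-4-methylphenyl]-4-oxopent-2-enoate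
Conditions: LiAlH4 (5 equiv), THF, 0 °C → 50 °C; then Rochelle salt
Reagents that add atoms: none
Why: Hydride opens the enol lactone at C1=O, and the aldehyde formed is reduced to the benzylic CH2OH. The chain carbonyl (old C3) is released as its enolate, which shields it from further hydride until work-up. This is reductive ring opening and sets the C1 oxidation level.

**Step 5**
Reactants: **7**; **14** dioxygen
Product: **6** dearomatised ortho-quinol (C6 ketone; C7 = C(OH)CH3, 7R; 8-hydroxy enol; 8a-CH2OH; 4a-CH2C(=O)CH=CHCO2tBu)
Conditions: Cu(MeCN)4PF6 (20 mol %), sparteine (its enantiomer chosen for 7R), O2 (1 atm), CH2Cl2, –20 °C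
Reagents that add atoms: dioxygen, O=O
Why: Copper/sparteine-mediated enantioselective hydroxylative oxidative dearomatisation attacks C7, the methyl-bearing carbon between the two phenols. The chiral Cu–phenolate–O2 complex fixes the C7 configuration (7R), and the dienone persists because C7 is quaternary.

**Step 6**
Reactants: **6**
Product: **5** tert-butyl (E)-3-[(7R)-7,8-dihydroxy-7-methyl-6-oxo-6,7-dihydro-1H-isochromen-3-yl]acrylate (8-enol, in tautomeric equilibrium with the 8-oxo-8aH form)
Conditions: PPTS (0.2 equiv), 4 Å MS, CH2Cl2, rt
Reagents that add atoms: none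
Why: Cyclodehydration by intramolecular hemiketalisation of the C3 ketone with the C1–OH, then loss of water, gives the conjugated vinylogous-ester pyran (C3=C4, C4a=C5). The C7 centre is untouched.

**Step 7**
Reactants: **5**
Product: **2** tert-butyl (E)-3-[(7R,8S,8aS)-7,8-dihydroxy-7-methyl-6-oxo-6,7,8,8a-tetrahydro-1H-isochromen-3-yl]acrylate
Conditions: NaBH(OAc)3 (5 equiv), AcOH/MeCN (1:1), 0 °C
Reagents that add atoms: none
Why: AcOH ketonises the enol, which lets C8a epimerise. The acetoxyborohydride binds the C7 tertiary OH and delivers hydride to C8=O from the face syn to that OH and anti to the C7-methyl (directed α-hydroxy-ketone reduction). This gives the 7,8-trans diol (8S), with C8a (S) trans to the new C8–O. The C6 carbonyl is a deactivated vinylogous ester and is not reduced.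

**Step 8**
Reactants: **2**; **3**
Product: **15** 8-O-[2,4-bis(TBSO)-6-methylbenzoyl] ester of **2**
Conditions: **3** (2 equiv), EDC·HCl, DMAP (0.5 equiv), CH2Cl2, 0 °C → rt
Reagents that add atoms: none
Why: Steglich esterification goes selectively at the secondary C8–OH, because the C7 tertiary OH is too hindered. The C7, C8 and C8a stereocentres are not involved.

**Step 9**
Reactants: **15**
Product: **16** the tert-butyl ester of the target (phenols free)
Conditions: HF·pyridine, pyridine/THF, 0 °C → rt, dark
Reagents that add atoms: none
Why: Fluoride cleaves the two aryl TBS ethers under mildly acidic, non-basic conditions. Avoiding base prevents E1cB loss of the C8 ester through the C8a–H/enone dienolate.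

**Step 10**
Reactants: **16**
Product: **1** target
Conditions: TFA/CH2Cl2 (1:4), anisole (10 equiv), 0 °C, 30 min
Reagents that add atoms: none
Why: Acidolysis of the tert-butyl ester (E1, losing isobutylene) gives the free acrylic acid. Anisole traps the tert-butyl cation so it does not alkylate the resorcinol ring. The vinylogous-ester pyran is acid-tolerant, and no stereocentre is changed.

## Compound list
1 | target, (7R,8S,8aS) | Cc1cc(O)cc(O)c1C(=O)O[C@H]1[C@@H]2COC(/C=C/C(=O)O)=CC2=CC(=O)[C@]1(C)O | target
2 | tert-butyl ester of 8-hydroxy core (7R,8S,8aS) | O[C@H]1[C@@H]2COC(/C=C/C(=O)OC(C)(C)C)=CC2=CC(=O)[C@]1(C)O | intermediate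
3 | 2,4-bis(TBSO)-6-methylbenzoic acid | Cc1cc(O[Si](C)(C)C(C)(C)C)cc(O[Si](C)(C)C(C)(C)C)c1C(=O)O | intermediate
4 | orsellinic acid | Cc1cc(O)cc(O)c1C(=O)O | starting material
5 | 8-enol dienone (7R) | OC1=C2COC(/C=C/C(=O)OC(C)(C)C)=CC2=CC(=O)[C@]1(C)O | intermediate
6 | dearomatised ortho-quinol (7R) | OC1=C(CO)C(=CC(=O)[C@]1(C)O)CC(=O)/C=C/C(=O)OC(C)(C)C | intermediate
7 | tert-butyl (E)-5-[3,5-dihydroxy-2-(hydroxymethyl)-4-methylphenyl]-4-oxopent-2-enoate | Cc1c(O)cc(CC(=O)/C=C/C(=O)OC(C)(C)C)c(CO)c1O | intermediate
8 | isocoumarin | Cc1c(O)cc2cc(/C=C/C(=O)OC(C)(C)C)oc(=O)c2c1O | intermediate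
9 | atraric acid (methyl 2,4-dihydroxy-3,6-dimethylbenzoate) | COC(=O)c1c(C)cc(O)c(C)c1O | starting material
10 | Weinreb amide of mono-tert-butyl fumarate | CON(C)C(=O)/C=C/C(=O)OC(C)(C)C | intermediate
11 | mono-tert-butyl fumarate | O=C(O)/C=C/C(=O)OC(C)(C)C | starting material
12 | N,O-dimethylhydroxylamine hydrochloride | CNOC.Cl | starting material (reagent)
13 | tert-butyldimethylsilyl chloride | CC(C)(C)[Si](C)(C)Cl | starting material (reagent)
14 | dioxygen | O=O | starting material (reagent)
15 | bis-TBS orsellinate ester | Cc1cc(O[Si](C)(C)C(C)(C)C)cc(O[Si](C)(C)C(C)(C)C)c1C(=O)O[C@H]1[C@@H]2COC(/C=C/C(=O)OC(C)(C)C)=CC2=CC(=O)[C@]1(C)O | intermediate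
16 | tert-butyl ester of the target | Cc1cc(O)cc(O)c1C(=O)O[C@H]1[C@@H]2COC(/C=C/C(=O)OC(C)(C)C)=CC2=CC(=O)[C@]1(C)O | intermediate

**Total steps:** 10. Steps 1 and 2 prepare the two coupling partners, **10** and **3**.
**Longest linear sequence:** 9 steps, from mono-tert-butyl fumarate (**11**): Step 1 (→**10**), Step 3 (→**8**), Step 4 (→**7**), Step 5 (→**6**), Step 6 (→**5**), Step 7 (→**2**), Step 8 (→**15**), Step 9 (→**16**), Step 10 (→**1**). Counted from atraric acid (**9**), the chain is 8 steps, and the orsellinic acid arm (Steps 2, 8, 9, 10) is shorter.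

## Three steps most likely to fail
1. **Step 3 (lateral acylation).** The highly anionic, electron-rich polyanion may add conjugately to the fumaramate instead of acylating.
   - Fallback: acylate with N-methoxy-N-methylacetamide to make the 3-methyl isocoumarin. Carry it through the same sequence, then build the CH=CH–CO2H chain from the vinylogous 3-CH3 of **5** by aldol condensation with glyoxylic acid.
2. **Step 5 (asymmetric dearomatisation).** The enantiomeric excess may be low, and the electron-rich substrate or the product's 1,8a-dihydro (1H-isochromene-dienone) core may be over-oxidised to the azaphilone.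
   - Fallback: use achiral PIFA/H2O dearomatisation of **7** and resolve the enantiomers of **5** or **2** by preparative chiral-phase HPLC. A chiral iodoarene-catalysed dearomatisation is a second alternative.
3. **Step 7 (C8/C8a reduction).** Hydroxyl-directed reduction of an α-hydroxy ketone is less reliable than the 1,3-directed case, and the C8a epimer ratio is unproven.
   - Fallback: reduce non-selectively, accept the cis-7,8-diol, and invert C8 in a Mitsunobu esterification of the alcohol with acid **3** (DIAD, PPh3). This installs the ester with inversion, and the C8a epimers are then separated.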